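Early in both runs target, crystals counted, jumps to 28.5% and 30.4% by 0.250 h. After that it climbs alongside the crystals, so set the two against each other and let time drop out.

in all of them: catalyst 53 mM
- Saturday's: substrate 1.3 M; run made earlier
- Thursday's: substrate 2.8 M; run made earlier
- flask: substrate 1.9 M; time 6.0 h

| run | time / h | target / % | crystals / % |
|---|---|---|---|
| Saturday's | 0.250 | 28.5 | 3.1 |
| Saturday's | 0.500 | 37.4 | 7.6 |
| Saturday's | 0.833 | 41.4 | 15.5 |
| Saturday's | 1.33 | 46.5 | 22.3 |
| Saturday's | 2.00 | 54.2 | 33.5 |
| Saturday's | 4.00 | 66.1 | 51.7 |
| Thursday's | 0.250 | 30.4 | 0.9 |
| Thursday's | 0.500 | 38.5 | 9.6 |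
| Thursday's | 0.833 | 43.0 | 15.3 |
| Thursday's | 1.33 | 48.9 | 24.1 |
| Thursday's | 2.00 | 55.2 | 34.2 |
| Thursday's | 4.00 | 70.2 | 56.3 |

(standard deviation of a reading: 1 percentage point)

- target is meant together with its crystals
- solid, in amounts per volume of the solution: crystals
- on the list of suspects stand: substrate + catalyst <-> target + catalyst; substrate <-> isomer of the product; crystals <-> target

1. how much target and crystals together there is at 6.0 h, in percent of the substrate charged
2. concentration of target in solution at 6.0 h, in percent of saturation

Pooled from 0.500 h to 4.00 h, the gain of target in the two runs over their gain of crystals is 0.665: call this ratio, read from the runs, the exchange rate.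

I take your flask to lie between the runs. Target rose at each reading of both runs, so I set the floor at Saturday's 66.1% at 4.00 h. Repeating Thursday's last two-hour gain gives a ceiling of 85.2%. To tighten this, note that crystals gained on average 25 percentage points from 0.500 h to 2.00 h and 20 points from there to 4.00 h, so their hourly pace fell by a factor 0.599. Let it fall so once more, and the last two hours add 12 points of crystals. The exchange rate turns that into my reckoning from the runs' mean at 4.00 h: 76.2%.

The forecast said 77.5% and 400% of saturation, holding that “Crystals then pull that equilibrium along”. Its 77.5% lies inside my bracket and above my reckoning.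

The flask gives 73.7% and 320%, with 73.7% below both figures.

    substrate + catalyst ⇌ target + catalyst, rate k1*[substrate]*[catalyst] forward; the back reaction follows from the equilibrium constant (K = 0.620, k = 41.0 /M/h)
    substrate ⇌ isomer of the product (K = 1.70, k = 0.0700 /h)
    crystals ⇌ target, rate k3*(cs3 - [target]) while solid is left; crystals form when [target] > cs3 (solubility = 48.0 mM, k = 0.740 /h)

Crystals are the main reason this flask reaches 73.7%: the same run with the saturation of target taken away stands at 30.6%. From 40.1% target and 9.71% crystals at 0.600 h, the exchange rate on this flask's 65.7% crystals gives 77.3%, against 73.7%. For the same flask left until 1.5 h, with 26.3% crystals, it gives 51.1%; the computed value is 50.6%.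

(The data are calculated with made-up constants, and the scatter is random.)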